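The constants are invented, and the outcome is calculated.

In a one-step world a yield grows with waiting until the reactant is gone. This flask runs a round instead (a catalytic cycle): L takes up E and becomes X, and X hands over to D, giving G and L again. But X can also turn into Z, which leaves the round, and G above its solubility falls out as Q, which still counts.

D 20 mM; E 21.0 mM; L 0.22 mM; time 20 h; volume of the second phase over the first 1.0

- noon: doubling the amount of E, all else as stated
- summer: doubling the dissolution coefficient of step 4, all else as stated
- dusk: doubling the solubility in step 4, all else as stated

1. how much G and Q together there is at 20 h, in percent of the D charged
2. concentration of G in solution at 5.0 h, in percent of saturation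
3. the change that raises the amount of G and Q together at 20 h, in percent of the D charged most ("none" if none brings more than 2 percentage points) (noon / summer / dusk / none)
4. amount of G and Q together at 20 h, in percent of the D charged, after noon

- amounts and yields of G count Q too
- in the second phase: E, J; everything else is in the first
- charges count per volume of the first phase; a concentration in a rate is the amount of a species over the volume of its own phase; every rate counts per litre of the first phase
- given per volume of solution although it is solid: Q
- run time (flask): 20 h

    L + E ⇌ X + J (K1 = 0.84, k1 = 730 L mol⁻¹ h⁻¹)
    D + X → G + L (k2 = 2300 L mol⁻¹ h⁻¹)
    X → Z (k3 = 0.41 h⁻¹)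
    Q ⇌ G, rate k4*(cs4 - [G]) while solid is left; crystals form when [G] > cs4 (cs4 = 10 mM, k4 = 48 h⁻¹)

Two amounts matter in this flask: the catalyst charged, 0.22 mM, and what I call the price, 0.178 mM, the amount of catalyst that goes to Z while D falls by a factor e. Each X chooses between D and Z, so the logarithm of the fall of D equals the Z made over the price, however E behaves. The charge over the price is 1.23, which puts the ceiling on the yield at 70.9 %.

X goes to Z far more slowly than it hands over to the charged D, so I take the share of X as if nothing were lost and add the loss as a correction. Once D is half used I take D, E and J as equal, and X is then 18.7 % of the live catalyst. Held over the whole run, that share puts the part lost to Z by 20 h at 78.5 %, which gives 62.0 %. With the charged D and E and no J yet, X is 25.0 % of the live catalyst; held up to 5.0 h, that share gives me 78.1 % of saturation.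

Q touches neither D nor X, so summer and dusk leave the total as it is. Reckoned again with D half used, noon lifts the share of X to 42.4 %, the part lost to 96.9 %, and the yield to 69.8 %. My choice is noon.

The forecast gives 63 %, 71 %, noon and 69.5 %, on the ground that “Deactivation limits conversion”. The flask gives 63.0 %, 74.2 %, noon with a gain of 6.7 percentage points, and 69.8 %.

In the flask Z holds 80.6 % of the catalyst at 20.0 h, and that loss, set against the price, gives 62.9 %. The price contains no D, so the neighbour charged with 8.0 mM of D has the same ceiling, and its Z of 98.3 % gives 70.2 %. The computed yield of that neighbour is 70.3 %.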